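## Structural features

The target is a 2,5-diaryl-3,4-dimethyloxolane whose two aryl groups are guaiacyl rings (3-methoxy, 4-oxygenated). Each phenolic oxygen carries the same arm, a 1-(3,4-dimethoxyphenyl)-1-hydroxypropan-2-yl group bound through its methyl-bearing carbon (C8; the carbinol carbon is C7). The oxolane holds four contiguous stereocentres, (2S,3S,4S,5R): the aryl groups at C2 and C5 are cis, the C4 methyl is cis to the C5 aryl, and the C3 methyl is trans to both the C2 aryl and the C4 methyl, so the two constitutionally equal halves of the ring differ in configuration. Each arm adds a vicinal erythro pair (C7 R next to C8 S), eight stereocentres in all. The fragile sites are the ring bonds C2–O1 and C5–O1 (benzylic ethers para to oxygen, which ionise with acid and can be hydrogenolysed), the benzylic C7 carbinols, and C8 of any α-aryloxy ketone precursor, which enolises. The real difficulty is the 4,5-cis aryl/methyl pair at an easily ionised benzylic carbon, a kinetic arrangement that has to be made stereospecifically while C2 takes the opposite relation to its own methyl neighbour. The second difficulty is that two identical arms must be finished without multiplying diastereomers. The key step uses C5 (a benzylic C–O carbon next to the methyl-bearing C4) and the cis relation of the two aryl groups across O1: an aldehyde oxygen that opens a trans-2-aryl-3-methylcyclopropane-1,1-diester with inversion forms O1–C5 with the cis pair, and the closure C2–C3 that follows gives the 2,5-cis ring.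

## Logic of the disconnections

19 to 18: the two C7–H bonds are removed, which turns both carbinols into ketones. Both C7 centres then arise in one operation under the influence of the neighbouring C8 ether oxygen, and each arm loses one stereocentre. The forward reduction must be erythro-selective at both ends and must not enolise C8.

18 to 11 and 17: the two C8–O(aryl) bonds are cut. A phenoxide and an α-sulfonyloxy ketone are a natural nucleophile/electrophile pair, and since the arms are identical one electrophile serves twice. The core is reduced to a bis-phenol with only the four ring stereocentres. The forward step must proceed with clean inversion at C8 and without base-induced epimerisation.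

17 to 15 and 14 (through 16), then 14 to 13 to 12: the aryl–carbonyl bond is cut and the sulfonate and acid functions are traced back to a chiral-pool hydroxy ester. C8 is bought rather than made. The acylation must go para to a methoxy group and leave the α-carbon untouched, and the hydroxyl must already be sulfonylated.

11 to 10, then 10 to 9 to 8 to 7: the two O-benzyl groups are put back, and the C3 methyl is traced through sulfonate and alcohol to an ester. An ester at C3 is what the ring-forming step leaves behind, and it is the only C3 substituent that can be equilibrated to the side the target needs. The reductions and the hydrogenolysis must leave the benzylic ring ethers alone.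

7 to 6: a second ester is added back at C3. C3 ceases to be a stereocentre and the ring carries the geminal diester that a malonate-derived partner provides. The forward loss of one ester must end with the survivor anti to both neighbours.

6 to 4 and 5: O1–C5 and C2–C3 are cut. This removes the ring, two stereocentres (C2, C5) and half of the carbon skeleton in one stroke, and leaves an aldehyde and a cyclopropane whose aryl carbon becomes C5 and whose methyl carbon becomes C4. The forward step must invert the aryl-bearing carbon without ionising it and close the ring 2,5-cis.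

4 to 3 and 2, then 2 to 1: the two cyclopropane bonds from the malonate carbon are cut, giving an E-alkene and a malonyl carbene equivalent. Both cyclopropane stereocentres then come from one face-selective, geometry-preserving addition. The forward step must be enantioselective on a trans-1,2-disubstituted, electron-rich alkene.

## Other disconnections considered

Alternative 1: The cut is at the two aryl C4–O bonds, on the aryl side of the ether oxygen instead of the C8 side. In the forward direction (2S,3S,4S,5R)-2,5-bis(4-bromo-3-methoxyphenyl)-3,4-dimethyloxolane A1 would be coupled at both bromides with (1R,2S)-1-(3,4-dimethoxyphenyl)-1-[(triisopropylsilyl)oxy]propan-2-ol A2 through its free C8 hydroxyl (Pd2(dba)3, a bulky di-tert-butyl biaryl phosphine, Cs2CO3) to give the bis-TIPS ether of the target A3, and fluoride would finish.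
- In favour: no bond to C8 is broken, so its configuration is retained; the erythro pair is fixed and purified on the small molecule A2; there is no enolisable ketone and no late double reduction.
- Against: the palladium alkoxide of a secondary alcohol has a β-hydrogen at C8, and with an electron-rich, ortho-methoxylated aryl bromide C–O reductive elimination is slow, so β-hydride elimination can compete at each of the two couplings. The alcohol is branched on both sides. Warm carbonate can also move the silyl group from O7 to O8 and change which oxygen couples. A1 cannot be drawn from cheap phenolic feedstock.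
- Comparison: on structure the two plans share the core. The alternative is better in that the arm stereochemistry is settled before the coupling, and it is one step shorter after the core (coupling and desilylation against hydrogenolysis, etherification and reduction). On mechanism the chosen plan uses an intrinsically easy SN2 displacement at an α-keto sulfonate and pays with two stereochemical risks, whereas the alternative places its whole risk on a cross-coupling near the limit of that reaction class.

Alternative 2: The cut is at O1–C2 with both arms already attached. In the forward direction mono-mesylation (MsCl, Et3N) of the C2-symmetric diol A4 (the (1R,2S,3S,4R)-1,4-diaryl-2,3-dimethylbutane-1,4-diol carrying both TBS-protected arms) would let the remaining hydroxyl displace the benzylic sulfonate with inversion and give the bis-TBS ether of the target A5; desilylation would finish.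
- In favour: the two carbinols are homotopic, so there is no site selectivity to solve, and the endgame is very short. The carbon that is inverted ends trans to its methyl neighbour, so the required sense of substitution coincides with the thermodynamic preference. Partial ionisation of the p-alkoxybenzylic sulfonate would therefore do less harm than in the chosen plan, where inversion must deliver the less stable cis pair; this is a point on which the alternative is better.
- Against: all eight stereocentres and both acid-sensitive arms must be carried through the construction of A4, which requires joining two arm-bearing halves and setting four new centres on a large substrate. Bis-mesylation and elimination to a styrene are available side paths, and the arms are lost if the late steps fail.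
- Comparison: the chosen plan keeps the valuable arms out of all ring chemistry and builds the ring from two simple partners, at the price of a contra-thermodynamic substitution. The alternative may have the shorter longest linear sequence, but the chosen plan exposes less advanced material to risk.

Key step: step 3

Assumptions and checks, each a remark on the chemistry:
- Benzyl (E)-isoeugenyl ether 3 is taken as a purchased compound and recrystallised to E purity, because any Z-alkene would pass through the cis-cyclopropane into the C5 epimer.
- The sense of induction of the bis(oxazoline) is not assigned in advance; whichever antipode gives (2S,3R)-4 is used.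
- In the reserve reduction with an oxazaborolidine (see the last section) the aryl group is assumed to act as the large substituent.
- Configurational bookkeeping was re-derived: 4 is (2S,3R); inversion at its C2 and retention at its C3 give (2R,4S,5R)-6; the change of the C2 descriptor from R in 6 to S in 7 reflects only the CIP ranking. No structure needed correction.
- One point of reasoning is tightened: since C4 is not touched, reversible opening of 4 cannot racemise it. The hazard is epimerisation at C5, so enantiopurity is fixed in step 2 and diastereopurity in step 3.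

## Route

Step 1
Reactants: 1 dimethyl malonate
Product: 2 phenyliodonium bis(methoxycarbonyl)methanide
Conditions: PhI(OAc)2, KOH, MeCN, 0 °C
Reagents that add atoms: (diacetoxyiodo)benzene, CC(=O)OI(OC(C)=O)c1ccccc1
Why: Deprotonated malonate exchanges both acetates on iodine and gives the stabilised iodonium ylide, a storable malonyl carbene source (iodonium ylide formation).

Step 2
Reactants: 3 benzyl (E)-isoeugenyl ether; 2 phenyliodonium bis(methoxycarbonyl)methanide
Product: 4 dimethyl (2S,3R)-2-[4-(benzyloxy)-3-methoxyphenyl]-3-methylcyclopropane-1,1-dicarboxylate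
Conditions: Cu(MeCN)4PF6 (5 mol %), Ph-BOX (6 mol %, the antipode that furnishes (2S,3R)-4), 4 Å MS, CH2Cl2, −20 °C; recrystallisation
Reagents that add atoms: none
Why: Monovalent copper bound to the C2-symmetric bis(oxazoline) converts the ylide into a copper malonyl carbene with loss of iodobenzene, and this adds to the electron-rich E-alkene in a concerted, geometry-preserving cyclopropanation, so the trans aryl/methyl relation is copied from the alkene. The ligand selects the alkene face and thereby sets both stereocentres together; recrystallisation is meant to raise the enantiomeric purity.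

Step 3
Reactants: 4 dimethyl (2S,3R)-2-[4-(benzyloxy)-3-methoxyphenyl]-3-methylcyclopropane-1,1-dicarboxylate; 5 4-(benzyloxy)-3-methoxybenzaldehyde (O-benzylvanillin)
Product: 6 dimethyl (2R,4S,5R)-2,5-bis[4-(benzyloxy)-3-methoxyphenyl]-4-methyloxolane-3,3-dicarboxylate
Conditions: Sn(OTf)2 (10 mol %), 5 (3 equiv), CH2Cl2, −20 °C
Reagents that add atoms: none
Why: Sn(OTf)2 binds both ester carbonyls of 4 and polarises the bond between the malonate carbon and the aryl-bearing carbon. The carbonyl oxygen of 5 attacks that benzylic carbon from the rear of the breaking bond, an SN2-like substitution on a tight ion pair, which forms O1–C5 with inversion and turns the trans aryl/methyl pair of 4 into the cis C5-aryl/C4-methyl pair, while C4 is carried through unchanged. The tin malonate enolate then adds to the oxocarbenium carbon and forms C2–C3; this closes the oxolane in a formally 5-endo-trig mode, which is routine when the acceptor is a heteroatom-stabilised cation. C5 is thus controlled by the configuration of the cyclopropane (stereospecific transfer), and C2 by the closing envelope, in which the aryl group of the E-oxocarbenium ion and the C5 aryl group are both pseudo-equatorial, which gives the 2,5-cis ring. The closest known reaction type is the Lewis acid-catalysed [3+2] annulation of aldehydes with enantioenriched 2-aryl cyclopropane-1,1-diesters, which gives 2,5-cis oxolanes with inversion at the donor carbon. The step needs substitution to outrun ionisation of the very electron-rich donor; because C4 is fixed, ionisation would not racemise the material but would epimerise C5 towards the more stable 4,5-trans series. The nucleophilic, electron-rich aldehyde in excess, the low temperature, the chelated malonate as a close counter-ion and the catalytic amount of Lewis acid are meant to secure the bimolecular path.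

Step 4
Reactants: 6 dimethyl (2R,4S,5R)-2,5-bis[4-(benzyloxy)-3-methoxyphenyl]-4-methyloxolane-3,3-dicarboxylate
Product: 7 methyl (2S,3S,4S,5R)-2,5-bis[4-(benzyloxy)-3-methoxyphenyl]-4-methyloxolane-3-carboxylate
Conditions: LiCl, H2O, DMSO, 150 °C
Reagents that add atoms: none
Why: Krapcho dealkoxycarbonylation: chloride demethylates one ester, the carboxylate loses CO2 and water protonates the ester enolate; under these equilibrating conditions the surviving ester should settle on the face opposite to the C2 aryl and the C4 methyl, which sets C3 under thermodynamic control. Ring opening by β-elimination of O1 is disfavoured because the C2–O1 bond lies near the nodal plane of the enolate.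

Step 5
Reactants: 7 methyl (2S,3S,4S,5R)-2,5-bis[4-(benzyloxy)-3-methoxyphenyl]-4-methyloxolane-3-carboxylate
Product: 8 {(2S,3R,4S,5R)-2,5-bis[4-(benzyloxy)-3-methoxyphenyl]-4-methyloxolan-3-yl}methanol
Conditions: LiAlH4, THF, 0 °C
Reagents that add atoms: none
Why: Hydride reduction of the ester to the primary alcohol; once the carbonyl is gone C3 can no longer epimerise, and the aryl ethers and the oxolane are inert to LiAlH4 at 0 °C.

Step 6
Reactants: 8 {(2S,3R,4S,5R)-2,5-bis[4-(benzyloxy)-3-methoxyphenyl]-4-methyloxolan-3-yl}methanol
Product: 9 {(2S,3R,4S,5R)-2,5-bis[4-(benzyloxy)-3-methoxyphenyl]-4-methyloxolan-3-yl}methyl methanesulfonate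
Conditions: MsCl, Et3N, CH2Cl2, 0 °C
Reagents that add atoms: methanesulfonyl chloride, CS(=O)(=O)Cl
Why: Sulfonylation of the primary alcohol under basic, non-ionising conditions; no stereocentre is touched.

Step 7
Reactants: 9 {(2S,3R,4S,5R)-2,5-bis[4-(benzyloxy)-3-methoxyphenyl]-4-methyloxolan-3-yl}methyl methanesulfonate
Product: 10 (2S,3S,4S,5R)-2,5-bis[4-(benzyloxy)-3-methoxyphenyl]-3,4-dimethyloxolane
Conditions: LiEt3BH, THF, 0 °C → rt
Reagents that add atoms: none
Why: SN2 displacement of the primary mesylate by hydride from LiEt3BH, which copes with β-branched primary sulfonates, turns CH2OMs into CH3 and completes the 3,4-trans-dimethyl pair.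

Step 8
Reactants: 10 (2S,3S,4S,5R)-2,5-bis[4-(benzyloxy)-3-methoxyphenyl]-3,4-dimethyloxolane
Product: 11 4,4'-[(2S,3S,4S,5R)-3,4-dimethyloxolane-2,5-diyl]bis(2-methoxyphenol)
Conditions: H2 (1 atm), Pd/C (10 wt %), EtOAc, rt
Reagents that add atoms: none
Why: Hydrogenolysis of the two aryl benzyl ethers, which cleave much faster than the dialkyl-type benzylic C–O bonds of the ring. In a neutral aprotic solvent at one atmosphere, with the reaction stopped after uptake of two equivalents, the ring should survive.

Step 9
Reactants: 12 methyl (R)-lactate
Product: 13 methyl (2R)-2-{[(4-methylphenyl)sulfonyl]oxy}propanoate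
Conditions: TsCl, Et3N, DMAP (cat.), CH2Cl2, 0 °C → rt
Reagents that add atoms: 4-methylbenzenesulfonyl chloride, Cc1ccc(cc1)S(=O)(=O)Cl
Why: Sulfonylation at oxygen; the C–O bond at the stereocentre is not broken, so the (R) configuration is kept.

Step 10
Reactants: 13 methyl (2R)-2-{[(4-methylphenyl)sulfonyl]oxy}propanoate
Product: 14 (2R)-2-{[(4-methylphenyl)sulfonyl]oxy}propanoic acid
Conditions: LiOH, THF/H2O, 0 °C; then aq. HCl
Reagents that add atoms: lithium hydroxide, [Li+].[OH-]
Why: Saponification at the activated acyl carbon at 0 °C should be faster than enolisation or displacement of the sulfonate, and the carboxylate once formed no longer enolises; acidification frees the acid.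

Step 11
Reactants: 14 (2R)-2-{[(4-methylphenyl)sulfonyl]oxy}propanoic acid; 15 1,2-dimethoxybenzene (veratrole)
Product: 17 (2R)-1-(3,4-dimethoxyphenyl)-1-oxopropan-2-yl 4-methylbenzenesulfonate, via (2R)-2-(tosyloxy)propanoyl chloride 16 (not isolated)
Conditions: (COCl)2, DMF (cat.), CH2Cl2, 0 °C → rt; then 15, AlCl3, CH2Cl2, 0 °C
Reagents that add atoms: none
Why: Acid chloride formation followed by Friedel–Crafts acylation; veratrole reacts para to one methoxy group, which gives the 3,4-dimethoxyphenyl ketone. The electron-poor α-carbon neither ionises nor enolises under these acidic conditions, so α-sulfonyloxy acyl chlorides of this kind acylate arenes with the configuration intact.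

Step 12
Reactants: 11 4,4'-[(2S,3S,4S,5R)-3,4-dimethyloxolane-2,5-diyl]bis(2-methoxyphenol); 17 (2R)-1-(3,4-dimethoxyphenyl)-1-oxopropan-2-yl 4-methylbenzenesulfonate
Product: 18 (2S,2'S)-2,2'-{[(2S,3S,4S,5R)-3,4-dimethyloxolane-2,5-diyl]bis[(2-methoxy-4,1-phenylene)oxy]}bis[1-(3,4-dimethoxyphenyl)propan-1-one]
Conditions: 17 (2.4 equiv), K2CO3, DMF, rt
Reagents that add atoms: none
Why: Twofold Williamson-type SN2 etherification: each phenoxide displaces the tosylate at the carbonyl-activated secondary carbon with inversion, (R) to (S) at C8. The mild base and ambient temperature are chosen to keep enolisation of the ketones slow.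

Step 13
Reactants: 18 (2S,2'S)-2,2'-{[(2S,3S,4S,5R)-3,4-dimethyloxolane-2,5-diyl]bis[(2-methoxy-4,1-phenylene)oxy]}bis[1-(3,4-dimethoxyphenyl)propan-1-one]
Product: 19 (1R,1'R,2S,2'S)-2,2'-{[(2S,3S,4S,5R)-3,4-dimethyloxolane-2,5-diyl]bis[(2-methoxy-4,1-phenylene)oxy]}bis[1-(3,4-dimethoxyphenyl)propan-1-ol]
Conditions: Zn(BH4)2, Et2O/THF, −20 °C
Reagents that add atoms: none
Why: Chelation-controlled hydride reduction: zinc bridges the carbonyl oxygen and the C8 ether oxygen (helped by the neighbouring methoxy group), and hydride enters from the side of the C8 hydrogen. This should give the erythro (1R,2S) arm at both ends (cyclic chelate model).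

## Compound list

1 | dimethyl malonate | COC(=O)CC(=O)OC | starting material
2 | phenyliodonium bis(methoxycarbonyl)methanide | COC(=O)[C-](C(=O)OC)[I+]c1ccccc1 | intermediate
3 | 1-(benzyloxy)-2-methoxy-4-[(E)-prop-1-en-1-yl]benzene (benzyl (E)-isoeugenyl ether) | C/C=C/c1ccc(OCc2ccccc2)c(OC)c1 | starting material
4 | dimethyl (2S,3R)-2-[4-(benzyloxy)-3-methoxyphenyl]-3-methylcyclopropane-1,1-dicarboxylate (aryl and methyl trans) | COC(=O)C1(C(=O)OC)[C@H](c2ccc(OCc3ccccc3)c(OC)c2)[C@H]1C | intermediate
5 | 4-(benzyloxy)-3-methoxybenzaldehyde (O-benzylvanillin) | COc1cc(C=O)ccc1OCc1ccccc1 | starting material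
6 | dimethyl (2R,4S,5R)-2,5-bis[4-(benzyloxy)-3-methoxyphenyl]-4-methyloxolane-3,3-dicarboxylate (aryls cis, C4 methyl cis to C5 aryl) | c1ccccc1COc2ccc([C@H]3O[C@@H](c4ccc(OCc5ccccc5)c(OC)c4)[C@@H](C)C3(C(=O)OC)C(=O)OC)cc2OC | intermediate
7 | methyl (2S,3S,4S,5R)-2,5-bis[4-(benzyloxy)-3-methoxyphenyl]-4-methyloxolane-3-carboxylate (ester trans to C2 aryl and C4 methyl) | c1ccccc1COc2ccc([C@H]3O[C@@H](c4ccc(OCc5ccccc5)c(OC)c4)[C@@H](C)[C@@H]3C(=O)OC)cc2OC | intermediate
8 | {(2S,3R,4S,5R)-2,5-bis[4-(benzyloxy)-3-methoxyphenyl]-4-methyloxolan-3-yl}methanol | c1ccccc1COc2ccc([C@H]3O[C@@H](c4ccc(OCc5ccccc5)c(OC)c4)[C@@H](C)[C@@H]3CO)cc2OC | intermediate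
9 | {(2S,3R,4S,5R)-2,5-bis[4-(benzyloxy)-3-methoxyphenyl]-4-methyloxolan-3-yl}methyl methanesulfonate | c1ccccc1COc2ccc([C@H]3O[C@@H](c4ccc(OCc5ccccc5)c(OC)c4)[C@@H](C)[C@@H]3COS(C)(=O)=O)cc2OC | intermediate
10 | (2S,3S,4S,5R)-2,5-bis[4-(benzyloxy)-3-methoxyphenyl]-3,4-dimethyloxolane | c1ccccc1COc2ccc([C@H]3O[C@@H](c4ccc(OCc5ccccc5)c(OC)c4)[C@@H](C)[C@@H]3C)cc2OC | intermediate
11 | 4,4'-[(2S,3S,4S,5R)-3,4-dimethyloxolane-2,5-diyl]bis(2-methoxyphenol) | Oc1ccc([C@H]2O[C@@H](c3ccc(O)c(OC)c3)[C@@H](C)[C@@H]2C)cc1OC | intermediate
12 | methyl (R)-lactate | COC(=O)[C@@H](C)O | starting material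
13 | methyl (2R)-2-{[(4-methylphenyl)sulfonyl]oxy}propanoate | COC(=O)[C@@H](C)OS(=O)(=O)c1ccc(C)cc1 | intermediate
14 | (2R)-2-{[(4-methylphenyl)sulfonyl]oxy}propanoic acid | OC(=O)[C@@H](C)OS(=O)(=O)c1ccc(C)cc1 | intermediate
15 | 1,2-dimethoxybenzene (veratrole) | COc1ccccc1OC | starting material
16 | (2R)-2-(tosyloxy)propanoyl chloride | ClC(=O)[C@@H](C)OS(=O)(=O)c1ccc(C)cc1 | intermediate
17 | (2R)-1-(3,4-dimethoxyphenyl)-1-oxopropan-2-yl 4-methylbenzenesulfonate | COc1ccc(C(=O)[C@@H](C)OS(=O)(=O)c2ccc(C)cc2)cc1OC | intermediate
18 | (2S,2'S)-2,2'-{[(2S,3S,4S,5R)-3,4-dimethyloxolane-2,5-diyl]bis[(2-methoxy-4,1-phenylene)oxy]}bis[1-(3,4-dimethoxyphenyl)propan-1-one] | COc1ccc(C(=O)[C@H](C)Oc2ccc([C@H]3O[C@@H](c4ccc(O[C@@H](C)C(=O)c5ccc(OC)c(OC)c5)c(OC)c4)[C@@H](C)[C@@H]3C)cc2OC)cc1OC | intermediate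
19 | (1R,1'R,2S,2'S)-2,2'-{[(2S,3S,4S,5R)-3,4-dimethyloxolane-2,5-diyl]bis[(2-methoxy-4,1-phenylene)oxy]}bis[1-(3,4-dimethoxyphenyl)propan-1-ol] | COc1ccc([C@@H](O)[C@H](C)Oc2ccc([C@H]3O[C@@H](c4ccc(O[C@@H](C)[C@H](O)c5ccc(OC)c(OC)c5)c(OC)c4)[C@@H](C)[C@@H]3C)cc2OC)cc1OC | target

## Step count and least certain steps

Total: 13 steps. Longest linear sequence: 10 steps (steps 1–8, 12 and 13, from 1 to 19). The arm (steps 9–11) is made separately and joins at step 12.

**Step 3 (key step).** The donor carbon carries a 4-alkoxy-3-methoxyphenyl group, so ionisation of the activated cyclopropane bond may run ahead of capture by the aldehyde, and the Lewis acid may re-ionise the benzylic C5–O bond of the product. Either process would erode the inversion and lead towards the more stable 4,5-trans series; 2,5-cis closure could also be eroded by reversible C2–C3 cleavage. Lower temperature or another Lewis acid (AlCl3, SnCl4, Hf(OTf)4) would be tried.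

**Step 2.** Face discrimination by the copper–bis(oxazoline) carbene on a trans-1,2-disubstituted, electron-rich alkene may be insufficient, and the copper Lewis acid may open the product or divert the carbene into a formal [3+2] addition giving a dihydrofuran. Ligands with side arms on the bridging carbon would be screened first. The fallback replaces asymmetric catalysis by resolution; it sets out from 3 and 2 and returns at 4. Cyclopropanation with Rh2(esp)2 in CH2Cl2 gives racemic dimethyl (2RS,3SR)-2-[4-(benzyloxy)-3-methoxyphenyl]-3-methylcyclopropane-1,1-dicarboxylate F1, which is separated by preparative chromatography on a polysaccharide chiral stationary phase; the (2S,3R) half is 4.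

**Step 4.** At 150 °C the ester enolate may eliminate O1 (retro-oxa-Michael opening, then lactonisation of the freed alkoxide), or protonation may stop at the kinetic C3 epimer with the ester cis to both neighbours. A short treatment with DBU would complete the equilibration in the second case. The fallback avoids the hot halide conditions; it sets out from 6 and returns at 7. One equivalent of KOH in MeOH/THF/H2O at room temperature should hydrolyse the less hindered ester, the one on the face opposite to the C2 aryl and the C4 methyl, to (2R,3R,4S,5R)-2,5-bis[4-(benzyloxy)-3-methoxyphenyl]-3-(methoxycarbonyl)-4-methyloxolane-3-carboxylic acid F2. Heating F2 in toluene at about 110 °C should decarboxylate it through the neutral enol, and DBU would bring the ester to the thermodynamic side, 7.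

**Step 12.** Carbonate may enolise 17 or the α-aryloxy ketone arms and so epimerise C8, at two sites, and the second etherification may stall. The fallback sets C8 at a non-enolisable alcohol carbon; it sets out from 11 and 12 and returns at 18.
- Mitsunobu etherification of both phenols with 12 (PPh3, DIAD, THF, 0 °C → rt) proceeds with inversion and gives dimethyl (2S,2'S)-2,2'-{[(2S,3S,4S,5R)-3,4-dimethyloxolane-2,5-diyl]bis[(2-methoxy-4,1-phenylene)oxy]}dipropanoate F3.
- Me(MeO)NH·HCl and iPrMgCl (THF, −20 °C) convert F3 into (2S,2'S)-2,2'-{[(2S,3S,4S,5R)-3,4-dimethyloxolane-2,5-diyl]bis[(2-methoxy-4,1-phenylene)oxy]}bis(N-methoxy-N-methylpropanamide) F4.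
- Purchased 3,4-dimethoxyphenylmagnesium bromide (THF, 0 °C) gives 18 on work-up, so the ketone meets base only briefly.

**Step 13.** The aryl ether oxygen is a weak donor, so chelation may be incomplete and facial selectivity may fall at one or both carbonyls; the resulting diastereomers would be hard to separate at the last step. The fallback replaces substrate (chelate) control by catalyst control; it sets out from 18 and returns at 19. (R)-2-Methyl-CBS-oxazaborolidine with BH3·SMe2 in THF at −20 °C would select the carbonyl face through the catalyst and should give the (R) carbinols without basic conditions. No new compound arises (entry F0).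

## Further compounds

F1 | step 2 | racemic dimethyl (2RS,3SR)-2-[4-(benzyloxy)-3-methoxyphenyl]-3-methylcyclopropane-1,1-dicarboxylate | COC(=O)C1(C(=O)OC)[C@H](c2ccc(OCc3ccccc3)c(OC)c2)[C@H]1C.COC(=O)C1(C(=O)OC)[C@@H](c2ccc(OCc3ccccc3)c(OC)c2)[C@@H]1C
F2 | step 4 | (2R,3R,4S,5R)-2,5-bis[4-(benzyloxy)-3-methoxyphenyl]-3-(methoxycarbonyl)-4-methyloxolane-3-carboxylic acid | c1ccccc1COc2ccc([C@H]3O[C@@H](c4ccc(OCc5ccccc5)c(OC)c4)[C@@H](C)[C@]3(C(=O)OC)C(=O)O)cc2OC
F3 | step 12 | dimethyl (2S,2'S)-2,2'-{[(2S,3S,4S,5R)-3,4-dimethyloxolane-2,5-diyl]bis[(2-methoxy-4,1-phenylene)oxy]}dipropanoate | COC(=O)[C@H](C)Oc1ccc([C@H]2O[C@@H](c3ccc(O[C@@H](C)C(=O)OC)c(OC)c3)[C@@H](C)[C@@H]2C)cc1OC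
F4 | step 12 | (2S,2'S)-2,2'-{[(2S,3S,4S,5R)-3,4-dimethyloxolane-2,5-diyl]bis[(2-methoxy-4,1-phenylene)oxy]}bis(N-methoxy-N-methylpropanamide) | CON(C)C(=O)[C@H](C)Oc1ccc([C@H]2O[C@@H](c3ccc(O[C@@H](C)C(=O)N(C)OC)c(OC)c3)[C@@H](C)[C@@H]2C)cc1OC
F0 | step 13 | none | none
A1 | alternative 1 | (2S,3S,4S,5R)-2,5-bis(4-bromo-3-methoxyphenyl)-3,4-dimethyloxolane | Brc1ccc([C@H]2O[C@@H](c3ccc(Br)c(OC)c3)[C@@H](C)[C@@H]2C)cc1OC
A2 | alternative 1 | (1R,2S)-1-(3,4-dimethoxyphenyl)-1-[(triisopropylsilyl)oxy]propan-2-ol | COc1ccc([C@@H](O[Si](C(C)C)(C(C)C)C(C)C)[C@H](C)O)cc1OC
A3 | alternative 1 | bis-TIPS ether of the target | COc1ccc([C@@H](O[Si](C(C)C)(C(C)C)C(C)C)[C@H](C)Oc2ccc([C@H]3O[C@@H](c4ccc(O[C@@H](C)[C@H](O[Si](C(C)C)(C(C)C)C(C)C)c5ccc(OC)c(OC)c5)c(OC)c4)[C@@H](C)[C@@H]3C)cc2OC)cc1OC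
A4 | alternative 2 | (1R,2S,3S,4R)-1,4-bis(4-{[(1R,2S)-1-[(tert-butyldimethylsilyl)oxy]-1-(3,4-dimethoxyphenyl)propan-2-yl]oxy}-3-methoxyphenyl)-2,3-dimethylbutane-1,4-diol | COc1ccc([C@@H](O[Si](C)(C)C(C)(C)C)[C@H](C)Oc2ccc([C@H](O)[C@@H](C)[C@H](C)[C@@H](O)c3ccc(O[C@@H](C)[C@H](O[Si](C)(C)C(C)(C)C)c4ccc(OC)c(OC)c4)c(OC)c3)cc2OC)cc1OC
A5 | alternative 2 | bis-TBS ether of the target | COc1ccc([C@@H](O[Si](C)(C)C(C)(C)C)[C@H](C)Oc2ccc([C@H]3O[C@@H](c4ccc(O[C@@H](C)[C@H](O[Si](C)(C)C(C)(C)C)c5ccc(OC)c(OC)c5)c(OC)c4)[C@@H](C)[C@@H]3C)cc2OC)cc1OC
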